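## Analysis of the target

Palstatin (22) is a flavonolignan. A 5,7-dihydroxyflavone (rings A and C) carries a ring B (C1'–C6') that is fused through the oxygens on C3' and C4' to a 1,4-dioxane and bears a methoxy group at C5'. The dioxane carbons are C7'', which carries a 4-hydroxy-3,5-dimethoxyphenyl (syringyl) ring, and C8'', which carries the hydroxymethyl carbon C9''. These are the only stereocentres. Both are R, the two substituents are trans on the dioxane, and in the open chain this corresponds to a threo (syn) arrangement of the two oxygens. The C7''–O bond is a benzylic aryl ether next to an electron-rich ring, so strong acid can ionise it and long hydrogenation can cleave it. The free phenols oxidise easily in base, and the C2=C3 bond of ring C can be over-reduced. The difficulty lies in the orientation of the dioxane (C7''–O on C3' and C8''–O on C4', not the reverse) together with the absolute and relative configuration at C7'' and C8''. The strategy rests on one feature: C3', the ring B carbon whose oxygen is bound to C7'', lies ortho to the C4' oxygen and meta to C1'. That is exactly where 5-bromovanillin (1) carries bromine, and its hydroxyl, methoxy and formyl groups already map onto C4'–O, C5'–OMe and C1'.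

## Retrosynthetic reasoning

**Protecting groups (22 to 21).** The four hydroxyl groups of 22 (C5, C7, C9'' and the syringyl C4'') are traced back to benzyl ethers in flavone 21. One group type was chosen so that a single hydrogenolysis ends the route. Benzyl ethers should pass organomagnesium and hydride reagents, carbonate base with palladium, dilute acid, hydroxide and hot iodine unchanged.

**Ring C (21 to 19 to 17 and 18).** The O1–C2 bond and the C2=C3 unsaturation are taken back to the 2'-hydroxychalcone 19. Its central C=C bond is then cut to aldehyde 17 and acetophenone 18. This places the junction between the two halves of the molecule at a bond made by condensation, keeps the ring A oxygens in a purchasable piece, and asks of the ring B fragment only a formyl group at C1', which 1 supplies. The forward reactions must condense and then cyclise oxidatively without touching C7'' or C8''; neither carries an acidic hydrogen.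

**Aldehyde masking (17 to 16).** The formyl group is carried as a cyclic acetal in 16 so that it survives the carbon nucleophile and the hydride used earlier. The forward step is a mild hydrolysis.

**Dioxane ring, the key cut (16 to 15).** The C3'–O bond is cut, which gives bromo alcohol 15. Cutting O–C7'' instead would need a substitution at an ionisable benzylic carbon, and cutting O(C4')–C8'' would need a substitution at a hindered secondary carbon inside a ring-forming step. The C3'–O cut leaves both stereocentres as spectators and puts the new bond on an sp2 carbon whose position is dictated by the bromine of 1. The forward reaction must join a secondary benzylic alkoxide to an electron-rich aryl bromide without oxidising the carbinol.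

**C7'' stereocentre (15 to 14).** The C7''–H bond is traced to ketone 14. The existing C8'' aryloxy centre should steer a bulky hydride to the threo alcohol, so no second chiral reagent is needed.

**C7''–aryl bond (14 to 9 and 12; 12 from 11 from 10).** The bond between the carbonyl carbon and the syringyl ring is cut to the N-methoxy-N-methylamide 9 and the arylmagnesium bromide 12. Compound 12 comes from benzyl ether 11 and thus from 4-bromo-2,6-dimethoxyphenol (10). The magnesium reagent is preferred to an aryllithium because an aryllithium could exchange with the C3' bromide of 9, which must stay in place for the key step. The amide stops the addition at the ketone stage.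

**C8''–O–C4' bond (9 to 8 to 7 and 2; 2 from 1).** Amide 9 comes from ester 8, whose aryl ether bond is cut to hydroxy ester 7 and phenol 2, the acetal of 1. The forward reaction is an SN2 etherification with inversion at a carbon α to an ester, which turns the (S) centre of 7 into the (R) centre required at C8''.

**Chiral pool (7 to 6 to 3).** Hydroxy ester 7 comes from hydroxy acid 6 and this from O-benzyl-L-serine (3) by diazotisation with retention. Compound 3 brings C7''–C9'' with the C9'' oxygen already benzylated and the stereocentre in the sense that one inversion converts into C8'' R.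

## Alternatives that were turned down

**Alternative 1:** The O(C3')–C7'' bond is cut instead. The precursor is the open-chain aryl ether A2, in which C7'' is a methylene group, C3' carries a free hydroxyl and the syringyl phenol is unprotected. In the forward sense, constant-current oxidation at a carbon anode in hexafluoroisopropanol with a tetrabutylammonium tetrafluoroborate electrolyte would convert the 4-alkylphenol into a para-quinone methide. The C3' hydroxyl would trap it and give the dioxane ester A1.
- In its favour: no halogen, transition metal or hydride step is needed; only C8'' has to be brought in; A1 carries its phenol and primary alcohol free. On atom economy and protecting-group economy it is stronger than the chosen route.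
- Against it: C7'' would be set only by the energy difference between trans and cis dioxane after addition to a planar quinone methide, not by a stereospecific event.
- A1 is itself a 4-alkylphenol with a benzylic hydrogen that is now also flanked by an ether oxygen, so it should be oxidised at least as readily as A2. Over-oxidation, ring opening and quinone formation would compete.
- The C3' phenol of A2 is a second oxidisable site, and a dehydrogenative benzylic etherification that closes a dioxane would have to be worked out on this substrate.
- The methyl ester of A1 needs the longer diketone route to ring C, for which the phenol and the alcohol must be protected after all, so the step advantage is lost.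
- In its place the chosen strategy offers a ring closure of a known reaction class in which both stereocentres are set beforehand and merely carried through.

**Alternative 2:** Here the dioxane is taken as already made and the key cut is moved to ring C. The O1–C8a bond of the 5,7-difluoroflavone A3 is traced back to the 1,3-diketone A4, which carries a 2,4,6-trifluorophenyl ring. In the forward sense K2CO3 in DMF enolises A4 and the enolate oxygen displaces an ortho fluoride by addition–elimination. The two ortho positions are equivalent, so no regiochemical question arises.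
- In its favour: the closure is mild and non-oxidative and keeps hot iodine and acid away from the benzylic C7''–O bond. On this point it is gentler than the oxidative cyclisation of the chosen route.
- Against it: it solves the easiest ring of the molecule and leaves the orientation and configuration of the dioxane untouched, so a dioxane synthesis of the kind chosen here is needed anyway.
- The two remaining fluorines must then be exchanged for oxygen by two further aromatic substitutions with an alkoxide. The second is on a ring already deactivated by the first alkoxy group, and alkoxide can also add to C2 of the chromone and open ring C.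
- A4 needs a ring B acid derivative and an acylation or rearrangement sequence. The route is several steps longer than condensing aldehyde 17 with acetophenone 18, in which both ring A oxygens are present from the start.

**Alternative 3:** The O(C4')–C8'' bond is cut. Hydroxy aldehyde A5 is traced back to epoxide A6, in which C7'' is already bound through oxygen to C3', C8''–C9'' is a terminal epoxide and C4' carries a free hydroxyl. In the forward sense K2CO3 in methanol forms the C4' phenoxide, which attacks C8'' with inversion in a 6-exo opening and releases the C9'' hydroxyl.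
- In its favour: the closure is a stereospecific SN2 reaction, it is metal-free, and it frees the hydroxymethyl group without a protecting group. That is one benzyl ether fewer than in the chosen route, and the closure itself is as well founded as the palladium step.
- Against it: the phenoxide must attack the more substituted epoxide carbon next to the branched C7'', while 7-endo attack at the unhindered C9'' would give a benzodioxepine. A phenoxide para to a formyl group is also a weak nucleophile.
- The heavier burden is A6. Its C7''–O–C3' bond must be made with defined configuration at a benzylic carbon on an electron-rich ring, where substitution tends to pass through a cation and lose stereochemical information.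
- A6 also needs an epoxide of defined configuration, and the two neighbouring ring B hydroxyls must be told apart before alkylation. That is three stereo- or regiochemical decisions where the chosen route has two.
- The chosen strategy takes the ring B regiochemistry from the bromine of 1 and sets C7'' by a substrate-controlled reduction.

Key step: step 9

Assumption: ring B atoms are C1'–C6', the syringyl ring is C1''–C6'' and the three-carbon chain is C7''–C9''; acetophenone 18 is taken to be purchasable.

## Route

Step 1
Reactants: 1 5-bromovanillin (3-bromo-4-hydroxy-5-methoxybenzaldehyde)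
Product: 2 2-bromo-4-(1,3-dioxolan-2-yl)-6-methoxyphenol
Conditions: HOCH2CH2OH, TsOH·H2O (cat.), toluene, reflux, Dean–Stark; NaHCO3 work-up
Reagents that add atoms: ethylene glycol (ethane-1,2-diol), OCCO
Why: Acid-catalysed acetalisation with azeotropic removal of water; it masks the formyl group against the Grignard and hydride reagents used later and leaves the phenol free for the etherification, and no stereocentre is involved.

Step 2
Reactants: 3 O-benzyl-L-serine
Product: 6 (2S)-3-(benzyloxy)-2-hydroxypropanoic acid, via diazonium carboxylate 4 (not isolated), via alpha-lactone 5 (not isolated)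
Conditions: NaNO2, 1 M H2SO4 (aq.), 0 °C → rt
Reagents that add atoms: water, O
Why: Diazotisation of an α-amino acid (Van Slyke-type deamination): the carboxylate displaces dinitrogen from 4 to give α-lactone 5 and water opens it, two inversions that add up to retention, so the (S) configuration of 3 is kept; the benzyl ether is inert to cold dilute acid.

Step 3
Reactants: 6 (2S)-3-(benzyloxy)-2-hydroxypropanoic acid
Product: 7 methyl (2S)-3-(benzyloxy)-2-hydroxypropanoate
Conditions: MeOH, H2SO4 (cat.), 50 °C
Reagents that add atoms: methanol, CO
Why: Fischer esterification; the stereocentre does not enolise under acid, and the ester is needed because a free acid would intercept the Mitsunobu reagents in the next step.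

Step 4
Reactants: 7 methyl (2S)-3-(benzyloxy)-2-hydroxypropanoate; 2 2-bromo-4-(1,3-dioxolan-2-yl)-6-methoxyphenol
Product: 8 methyl (2R)-3-(benzyloxy)-2-[2-bromo-4-(1,3-dioxolan-2-yl)-6-methoxyphenoxy]propanoate
Conditions: PPh3, DIAD, THF, 0 °C → rt
Reagents that add atoms: none
Why: Mitsunobu etherification: the secondary hydroxyl of 7 is activated as an alkoxyphosphonium ion and displaced by the phenoxide of 2 (made more acidic by the ortho bromine) in an SN2 reaction at a carbon α to an ester, so the (S) centre is inverted to (R), the configuration of C8''; the acetal tolerates the neutral conditions.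

Step 5
Reactants: 8 methyl (2R)-3-(benzyloxy)-2-[2-bromo-4-(1,3-dioxolan-2-yl)-6-methoxyphenoxy]propanoate
Product: 9 (2R)-3-(benzyloxy)-2-[2-bromo-4-(1,3-dioxolan-2-yl)-6-methoxyphenoxy]-N-methoxy-N-methylpropanamide
Conditions: MeNH(OMe)·HCl, iPrMgCl, THF, −20 °C → 0 °C
Reagents that add atoms: N,O-dimethylhydroxylamine hydrochloride, CNOC.Cl
Why: Direct aminolysis of the methyl ester by the chloromagnesium amide of N,O-dimethylhydroxylamine (Weinreb amide formation); the amide anion acts as a nucleophile rather than a base at −20 °C, so C8'' should not epimerise, and iPrMgCl does not exchange with the electron-rich aryl bromide at this temperature.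

Step 6
Reactants: 10 4-bromo-2,6-dimethoxyphenol
Product: 11 2-(benzyloxy)-5-bromo-1,3-dimethoxybenzene
Conditions: BnBr, K2CO3, DMF, rt
Reagents that add atoms: benzyl bromide, BrCc1ccccc1
Why: Williamson ether synthesis on the phenoxide; the benzyl group protects the syringyl oxygen through Grignard formation and all later steps and leaves with the other benzyl groups at the end.

Step 7
Reactants: 11 2-(benzyloxy)-5-bromo-1,3-dimethoxybenzene; 9 (2R)-3-(benzyloxy)-2-[2-bromo-4-(1,3-dioxolan-2-yl)-6-methoxyphenoxy]-N-methoxy-N-methylpropanamide
Product: 14 (2R)-3-(benzyloxy)-1-[4-(benzyloxy)-3,5-dimethoxyphenyl]-2-[2-bromo-4-(1,3-dioxolan-2-yl)-6-methoxyphenoxy]propan-1-one, via arylmagnesium bromide 12 (not isolated), via tetrahedral magnesium adduct 13 (not isolated)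
Conditions: Mg turnings, BrCH2CH2Br (cat.), THF, 45 °C; then 9, THF, 0 °C; aq. NH4Cl, 0 °C
Reagents that add atoms: none
Why: Grignard formation followed by acylation with a Weinreb amide: adduct 13 is held as a five-membered magnesium chelate and cannot collapse before the quench, so one aryl group is delivered; the magnesium reagent does not undergo halogen–metal exchange with the C3' bromide, and the cold, weakly acidic quench should release ketone 14 without epimerising C8'' or eliminating benzyl alcohol; 14 is used at once.

Step 8
Reactants: 14 (2R)-3-(benzyloxy)-1-[4-(benzyloxy)-3,5-dimethoxyphenyl]-2-[2-bromo-4-(1,3-dioxolan-2-yl)-6-methoxyphenoxy]propan-1-one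
Product: 15 (1R,2R)-3-(benzyloxy)-1-[4-(benzyloxy)-3,5-dimethoxyphenyl]-2-[2-bromo-4-(1,3-dioxolan-2-yl)-6-methoxyphenoxy]propan-1-ol
Conditions: LiBH(s-Bu)3, THF, −78 °C; aq. NH4Cl
Reagents that add atoms: none
Why: Felkin–Anh (polar model) reduction by a bulky, non-chelating hydride: the C8''–OAr bond lies perpendicular to the carbonyl plane and hydride arrives anti to it past the C8'' hydrogen, which should give the syn (threo) alcohol and so set C7'' as R from C8'' R; the low temperature suppresses enolisation of the ketone.

Step 9
Reactants: 15 (1R,2R)-3-(benzyloxy)-1-[4-(benzyloxy)-3,5-dimethoxyphenyl]-2-[2-bromo-4-(1,3-dioxolan-2-yl)-6-methoxyphenoxy]propan-1-ol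
Product: 16 (2R,3R)-2-[(benzyloxy)methyl]-3-[4-(benzyloxy)-3,5-dimethoxyphenyl]-6-(1,3-dioxolan-2-yl)-8-methoxy-2,3-dihydro-1,4-benzodioxine
Conditions: Pd(OAc)2 (5 mol %), 2-(di-tert-butylphosphino)-1,1'-binaphthyl (6 mol %), Cs2CO3 (1.5 equiv), toluene, 70 °C
Reagents that add atoms: none
Why: This is a Buchwald–Hartwig-type palladium-catalysed intramolecular etherification of an aryl bromide with a secondary alcohol, a known way to 1,4-benzodioxanes. Pd(OAc)2 is reduced in the flask to zerovalent palladium, which inserts into the C3'–Br bond; Cs2CO3 turns the C7'' hydroxyl into the alkoxide that replaces bromide on divalent palladium, and C–O reductive elimination from the seven-membered oxapalladacycle forms the C3'–O bond. The six-membered dioxane therefore closes by reductive elimination at the metal and not by substitution at carbon, so no Baldwin-type constraint applies. No stereocentre is made: the C7''–O and C8''–O bonds are never broken, so the threo arrangement of 15 becomes the trans (2R,3R) dioxane of 16. The selectivity the step needs is reductive elimination ahead of β-hydride elimination from the benzylic palladium alkoxide, which would oxidise the carbinol and reduce off the bromine. The two tert-butyl groups and the binaphthyl backbone crowd the metal and speed up reductive elimination, and the short tether that leads to a six-membered ring works in the same direction. Regiochemistry is fixed by the substrate, because bromine sits only at C3'. The carbonate base is too weak to disturb the acetal, the benzyl ethers or the C8'' hydrogen.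

Step 10
Reactants: 16 (2R,3R)-2-[(benzyloxy)methyl]-3-[4-(benzyloxy)-3,5-dimethoxyphenyl]-6-(1,3-dioxolan-2-yl)-8-methoxy-2,3-dihydro-1,4-benzodioxine
Product: 17 (2R,3R)-2-[(benzyloxy)methyl]-3-[4-(benzyloxy)-3,5-dimethoxyphenyl]-8-methoxy-2,3-dihydro-1,4-benzodioxine-6-carbaldehyde
Conditions: 1 M HCl (aq.), THF, rt
Reagents that add atoms: water, O
Why: Acid-catalysed hydrolysis of the dioxolane of an electron-rich benzaldehyde, which is fast under conditions too mild to ionise the C7''–O benzylic ether, so the trans-dioxane should remain intact.

Step 11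
Reactants: 17 (2R,3R)-2-[(benzyloxy)methyl]-3-[4-(benzyloxy)-3,5-dimethoxyphenyl]-8-methoxy-2,3-dihydro-1,4-benzodioxine-6-carbaldehyde; 18 1-[2,4-bis(benzyloxy)-6-hydroxyphenyl]ethan-1-one
Product: 19 (2E)-1-[2,4-bis(benzyloxy)-6-hydroxyphenyl]-3-{(2R,3R)-2-[(benzyloxy)methyl]-3-[4-(benzyloxy)-3,5-dimethoxyphenyl]-8-methoxy-2,3-dihydro-1,4-benzodioxin-6-yl}prop-2-en-1-one
Conditions: KOH (50% aq.), EtOH–THF, rt
Reagents that add atoms: none
Why: Claisen–Schmidt condensation: the enolate of 18 adds to the non-enolisable aldehyde 17 and E1cB dehydration gives the conjugated E-chalcone; C7'' and C8'' carry no acidic hydrogen, and the 2'-hydroxyl stays free for ring closure.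

Step 12
Reactants: 19 (2E)-1-[2,4-bis(benzyloxy)-6-hydroxyphenyl]-3-{(2R,3R)-2-[(benzyloxy)methyl]-3-[4-(benzyloxy)-3,5-dimethoxyphenyl]-8-methoxy-2,3-dihydro-1,4-benzodioxin-6-yl}prop-2-en-1-one
Product: 21 5,7-bis(benzyloxy)-2-{(2R,3R)-2-[(benzyloxy)methyl]-3-[4-(benzyloxy)-3,5-dimethoxyphenyl]-8-methoxy-2,3-dihydro-1,4-benzodioxin-6-yl}-4H-chromen-4-one, via flavanone 20 (not isolated)
Conditions: I2 (10 mol %), DMSO, 120 °C
Reagents that add atoms: none
Why: Iodine-catalysed oxidative cyclisation of a 2'-hydroxychalcone: a 6-endo oxa-Michael closure gives flavanone 20, α-iodination and loss of HI give the flavone (the C2 centre of 20 disappears), and DMSO reoxidises HI to iodine; benzyl ethers are stable here, and should the C7''–O bond open reversibly under the acidic conditions it would reclose to the more stable trans isomer.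

Step 13
Reactants: 21 5,7-bis(benzyloxy)-2-{(2R,3R)-2-[(benzyloxy)methyl]-3-[4-(benzyloxy)-3,5-dimethoxyphenyl]-8-methoxy-2,3-dihydro-1,4-benzodioxin-6-yl}-4H-chromen-4-one
Product: 22 palstatin, 5,7-dihydroxy-2-[(2R,3R)-3-(4-hydroxy-3,5-dimethoxyphenyl)-2-(hydroxymethyl)-8-methoxy-2,3-dihydro-1,4-benzodioxin-6-yl]-4H-chromen-4-one
Conditions: H2 (1 atm), 10% Pd/C, THF–MeOH, rt; stopped when 21 and partly debenzylated material are consumed
Reagents that add atoms: none
Why: Catalytic hydrogenolysis of the four benzyl ethers (C5, C7, C9'' and the syringyl oxygen); the ring-bound, doubly substituted C7''–O bond and the conjugated C2=C3 bond should react more slowly than unhindered O-benzyl groups, so the reaction is halted at full debenzylation.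

## Compound list

1 | 5-bromovanillin (3-bromo-4-hydroxy-5-methoxybenzaldehyde) | COc1cc(C=O)cc(Br)c1O | starting material
2 | 2-bromo-4-(1,3-dioxolan-2-yl)-6-methoxyphenol | COc1cc(C2OCCO2)cc(Br)c1O | intermediate
3 | O-benzyl-L-serine | N[C@@H](COCc1ccccc1)C(=O)O | starting material
4 | (2S)-3-(benzyloxy)-2-diazoniopropanoate | N#[N+][C@@H](COCc1ccccc1)C(=O)[O-] | intermediate (not isolated)
5 | (3R)-3-[(benzyloxy)methyl]oxiran-2-one | O=C1O[C@@H]1COCc2ccccc2 | intermediate (not isolated)
6 | (2S)-3-(benzyloxy)-2-hydroxypropanoic acid | O[C@@H](COCc1ccccc1)C(=O)O | intermediate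
7 | methyl (2S)-3-(benzyloxy)-2-hydroxypropanoate | COC(=O)[C@@H](O)COCc1ccccc1 | intermediate
8 | methyl (2R)-3-(benzyloxy)-2-[2-bromo-4-(1,3-dioxolan-2-yl)-6-methoxyphenoxy]propanoate | COC(=O)[C@@H](COCc1ccccc1)Oc2c(Br)cc(C3OCCO3)cc2OC | intermediate
9 | (2R)-3-(benzyloxy)-2-[2-bromo-4-(1,3-dioxolan-2-yl)-6-methoxyphenoxy]-N-methoxy-N-methylpropanamide | CON(C)C(=O)[C@@H](COCc1ccccc1)Oc2c(Br)cc(C3OCCO3)cc2OC | intermediate
10 | 4-bromo-2,6-dimethoxyphenol | COc1cc(Br)cc(OC)c1O | starting material
11 | 2-(benzyloxy)-5-bromo-1,3-dimethoxybenzene | COc1cc(Br)cc(OC)c1OCc2ccccc2 | intermediate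
12 | [4-(benzyloxy)-3,5-dimethoxyphenyl]magnesium bromide | COc1cc([Mg]Br)cc(OC)c1OCc2ccccc2 | intermediate (not isolated)
13 | bromomagnesium (2R)-3-(benzyloxy)-1-[4-(benzyloxy)-3,5-dimethoxyphenyl]-2-[2-bromo-4-(1,3-dioxolan-2-yl)-6-methoxyphenoxy]-1-[methoxy(methyl)amino]propan-1-olate (C1 not defined) | COc1cc(C(O[Mg]Br)(N(C)OC)[C@@H](COCc2ccccc2)Oc3c(Br)cc(C4OCCO4)cc3OC)cc(OC)c1OCc5ccccc5 | intermediate (not isolated)
14 | (2R)-3-(benzyloxy)-1-[4-(benzyloxy)-3,5-dimethoxyphenyl]-2-[2-bromo-4-(1,3-dioxolan-2-yl)-6-methoxyphenoxy]propan-1-one | COc1cc(C(=O)[C@@H](COCc2ccccc2)Oc3c(Br)cc(C4OCCO4)cc3OC)cc(OC)c1OCc5ccccc5 | intermediate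
15 | (1R,2R)-3-(benzyloxy)-1-[4-(benzyloxy)-3,5-dimethoxyphenyl]-2-[2-bromo-4-(1,3-dioxolan-2-yl)-6-methoxyphenoxy]propan-1-ol | COc1cc([C@@H](O)[C@@H](COCc2ccccc2)Oc3c(Br)cc(C4OCCO4)cc3OC)cc(OC)c1OCc5ccccc5 | intermediate
16 | (2R,3R)-2-[(benzyloxy)methyl]-3-[4-(benzyloxy)-3,5-dimethoxyphenyl]-6-(1,3-dioxolan-2-yl)-8-methoxy-2,3-dihydro-1,4-benzodioxine | COc1cc([C@H]2Oc3cc(C4OCCO4)cc(OC)c3O[C@@H]2COCc5ccccc5)cc(OC)c1OCc6ccccc6 | intermediate
17 | (2R,3R)-2-[(benzyloxy)methyl]-3-[4-(benzyloxy)-3,5-dimethoxyphenyl]-8-methoxy-2,3-dihydro-1,4-benzodioxine-6-carbaldehyde | COc1cc([C@H]2Oc3cc(C=O)cc(OC)c3O[C@@H]2COCc4ccccc4)cc(OC)c1OCc5ccccc5 | intermediate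
18 | 1-[2,4-bis(benzyloxy)-6-hydroxyphenyl]ethan-1-one | CC(=O)c1c(O)cc(OCc2ccccc2)cc1OCc3ccccc3 | starting material
19 | (2E)-1-[2,4-bis(benzyloxy)-6-hydroxyphenyl]-3-{(2R,3R)-2-[(benzyloxy)methyl]-3-[4-(benzyloxy)-3,5-dimethoxyphenyl]-8-methoxy-2,3-dihydro-1,4-benzodioxin-6-yl}prop-2-en-1-one | COc1cc([C@H]2Oc3cc(/C=C/C(=O)c4c(O)cc(OCc5ccccc5)cc4OCc6ccccc6)cc(OC)c3O[C@@H]2COCc7ccccc7)cc(OC)c1OCc8ccccc8 | intermediate
20 | 5,7-bis(benzyloxy)-2-{(2R,3R)-2-[(benzyloxy)methyl]-3-[4-(benzyloxy)-3,5-dimethoxyphenyl]-8-methoxy-2,3-dihydro-1,4-benzodioxin-6-yl}-2,3-dihydro-4H-chromen-4-one (C2 epimers) | COc1cc([C@H]2Oc3cc(C4CC(=O)c5c(OCc6ccccc6)cc(OCc7ccccc7)cc5O4)cc(OC)c3O[C@@H]2COCc8ccccc8)cc(OC)c1OCc9ccccc9 | intermediate (not isolated)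
21 | 5,7-bis(benzyloxy)-2-{(2R,3R)-2-[(benzyloxy)methyl]-3-[4-(benzyloxy)-3,5-dimethoxyphenyl]-8-methoxy-2,3-dihydro-1,4-benzodioxin-6-yl}-4H-chromen-4-one | COc1cc([C@H]2Oc3cc(-c4cc(=O)c5c(OCc6ccccc6)cc(OCc7ccccc7)cc5o4)cc(OC)c3O[C@@H]2COCc8ccccc8)cc(OC)c1OCc9ccccc9 | intermediate
22 | palstatin, 5,7-dihydroxy-2-[(2R,3R)-3-(4-hydroxy-3,5-dimethoxyphenyl)-2-(hydroxymethyl)-8-methoxy-2,3-dihydro-1,4-benzodioxin-6-yl]-4H-chromen-4-one | COc1cc([C@H]2Oc3cc(-c4cc(=O)c5c(O)cc(O)cc5o4)cc(OC)c3O[C@@H]2CO)cc(OC)c1O | target

## Step count and least certain steps

Total: 13 steps. Longest linear sequence: 11 steps, from 3 to 22 through steps 2, 3, 4, 5, 7, 8, 9, 10, 11, 12 and 13. Steps 1 and 6 are side branches.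

**Step 9 (key step).** The most likely failure is β-hydride elimination from the palladium alkoxide of the benzylic alcohol, which would oxidise C7'' and reduce off the bromine. Oxidative addition into the electron-rich, ortho-oxygenated bromide may also be slow. The fallback forms the other dioxane bond and sets out from 15. Miyaura borylation (PdCl2(dppf), bis(pinacolato)diboron, KOAc, dioxane, 80 °C) should give (1R,2R)-3-(benzyloxy)-1-[4-(benzyloxy)-3,5-dimethoxyphenyl]-2-[4-(1,3-dioxolan-2-yl)-2-methoxy-6-(4,4,5,5-tetramethyl-1,3,2-dioxaborolan-2-yl)phenoxy]propan-1-ol F1. Oxidation with NaBO3·4H2O in THF–water should give the phenol (1R,2R)-3-(benzyloxy)-1-[4-(benzyloxy)-3,5-dimethoxyphenyl]-2-[4-(1,3-dioxolan-2-yl)-2-hydroxy-6-methoxyphenoxy]propan-1-ol F2. A sulfonic acid resin (Amberlyst 15) in toluene at 60 °C, followed by dilute aqueous acid, should then ionise C7'', let the C3' hydroxyl capture the benzylic cation to give the thermodynamically preferred trans-dioxane, and remove the acetal in the same operation. C8'' is not touched. The fallback rejoins the route at aldehyde 17.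

**Step 8.** Facial selectivity may be poor if lithium chelation between the carbonyl and the ether oxygens competes with the Felkin–Anh pathway, and enolisation would erode C8''. The fallback replaces substrate control by catalyst control. It sets out from 14 and uses asymmetric transfer hydrogenation with RuCl(p-cymene)[(S,S)-TsDPEN] in HCO2H/Et3N, the catalyst enantiomer whose aryl-ketone facial preference corresponds to C7'' R here. It returns at 15 and passes through no new compound.

**Step 4.** The phenol of 2 is flanked by bromine and methoxy, so the SN2 displacement may be slow. Elimination of the activated hydroxyl toward a benzyloxyacrylate, or incomplete inversion, could then intervene. The fallback separates activation from displacement and sets out from 7. Tf2O and 2,6-lutidine in CH2Cl2 at −78 °C should give methyl (2S)-3-(benzyloxy)-2-{[(trifluoromethyl)sulfonyl]oxy}propanoate F3. The potassium phenoxide of 2 (K2CO3, MeCN, 0 °C → rt) should then displace the triflate with inversion. The fallback returns at 8.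

**Step 7.** The Grignard reagent may deprotonate C8'' of the amide instead of adding, which would cause epimerisation or β-elimination of benzyloxide. Grignard formation from the electron-rich bromide 11 may also be sluggish. The fallback changes the electrophile and sets out from 8. i-Bu2AlH in toluene at −78 °C should give (2R)-3-(benzyloxy)-2-[2-bromo-4-(1,3-dioxolan-2-yl)-6-methoxyphenoxy]propanal F4. Addition of 12 at −78 °C should give (2R)-3-(benzyloxy)-1-[4-(benzyloxy)-3,5-dimethoxyphenyl]-2-[2-bromo-4-(1,3-dioxolan-2-yl)-6-methoxyphenoxy]propan-1-ol F5 as a mixture of C1 epimers. Dess–Martin periodinane buffered with NaHCO3 should then give the ketone. The fallback returns at 14.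

**Step 13.** Over-reduction of the C2=C3 bond of ring C, or hydrogenolytic opening of the benzylic C7''–O bond of the dioxane, could accompany removal of the slower benzyl ethers. The fallback removes the benzyl groups without hydrogen. It sets out from 21 and uses BCl3 with pentamethylbenzene as cation scavenger in CH2Cl2 at −78 °C. It returns at 22 and passes through no new compound.

## Further compounds

F1 | step 9 | (1R,2R)-3-(benzyloxy)-1-[4-(benzyloxy)-3,5-dimethoxyphenyl]-2-[4-(1,3-dioxolan-2-yl)-2-methoxy-6-(4,4,5,5-tetramethyl-1,3,2-dioxaborolan-2-yl)phenoxy]propan-1-ol | COc1cc([C@@H](O)[C@@H](COCc2ccccc2)Oc3c(B4OC(C)(C)C(C)(C)O4)cc(C5OCCO5)cc3OC)cc(OC)c1OCc6ccccc6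
F2 | step 9 | (1R,2R)-3-(benzyloxy)-1-[4-(benzyloxy)-3,5-dimethoxyphenyl]-2-[4-(1,3-dioxolan-2-yl)-2-hydroxy-6-methoxyphenoxy]propan-1-ol | COc1cc([C@@H](O)[C@@H](COCc2ccccc2)Oc3c(O)cc(C4OCCO4)cc3OC)cc(OC)c1OCc5ccccc5
F0 | step 8 | none | none
F3 | step 4 | methyl (2S)-3-(benzyloxy)-2-{[(trifluoromethyl)sulfonyl]oxy}propanoate | COC(=O)[C@@H](OS(=O)(=O)C(F)(F)F)COCc1ccccc1
F4 | step 7 | (2R)-3-(benzyloxy)-2-[2-bromo-4-(1,3-dioxolan-2-yl)-6-methoxyphenoxy]propanal | O=C[C@@H](COCc1ccccc1)Oc2c(Br)cc(C3OCCO3)cc2OC
F5 | step 7 | (2R)-3-(benzyloxy)-1-[4-(benzyloxy)-3,5-dimethoxyphenyl]-2-[2-bromo-4-(1,3-dioxolan-2-yl)-6-methoxyphenoxy]propan-1-ol (C1 epimers) | COc1cc(C(O)[C@@H](COCc2ccccc2)Oc3c(Br)cc(C4OCCO4)cc3OC)cc(OC)c1OCc5ccccc5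
F0 | step 13 | none | none
A1 | alternative 1 | methyl (2R,3R)-3-(4-hydroxy-3,5-dimethoxyphenyl)-2-(hydroxymethyl)-8-methoxy-2,3-dihydro-1,4-benzodioxine-6-carboxylate | COc1cc([C@H]2Oc3cc(C(=O)OC)cc(OC)c3O[C@@H]2CO)cc(OC)c1O
A2 | alternative 1 | methyl 3-hydroxy-4-{[(2S)-1-hydroxy-3-(4-hydroxy-3,5-dimethoxyphenyl)propan-2-yl]oxy}-5-methoxybenzoate | COc1cc(C[C@@H](CO)Oc2c(O)cc(C(=O)OC)cc2OC)cc(OC)c1O
A3 | alternative 2 | 2-{(2R,3R)-2-[(benzyloxy)methyl]-3-[4-(benzyloxy)-3,5-dimethoxyphenyl]-8-methoxy-2,3-dihydro-1,4-benzodioxin-6-yl}-5,7-difluoro-4H-chromen-4-one | COc1cc([C@H]2Oc3cc(-c4cc(=O)c5c(F)cc(F)cc5o4)cc(OC)c3O[C@@H]2COCc6ccccc6)cc(OC)c1OCc7ccccc7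
A4 | alternative 2 | 1-{(2R,3R)-2-[(benzyloxy)methyl]-3-[4-(benzyloxy)-3,5-dimethoxyphenyl]-8-methoxy-2,3-dihydro-1,4-benzodioxin-6-yl}-3-(2,4,6-trifluorophenyl)propane-1,3-dione | COc1cc([C@H]2Oc3cc(C(=O)CC(=O)c4c(F)cc(F)cc4F)cc(OC)c3O[C@@H]2COCc5ccccc5)cc(OC)c1OCc6ccccc6
A5 | alternative 3 | (2R,3R)-3-[4-(benzyloxy)-3,5-dimethoxyphenyl]-2-(hydroxymethyl)-8-methoxy-2,3-dihydro-1,4-benzodioxine-6-carbaldehyde | COc1cc([C@H]2Oc3cc(C=O)cc(OC)c3O[C@@H]2CO)cc(OC)c1OCc4ccccc4
A6 | alternative 3 | 3-{(R)-[4-(benzyloxy)-3,5-dimethoxyphenyl][(2S)-oxiran-2-yl]methoxy}-4-hydroxy-5-methoxybenzaldehyde | COc1cc([C@@H](Oc2cc(C=O)cc(OC)c2O)[C@@H]3CO3)cc(OC)c1OCc4ccccc4
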